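## Retrosynthetic overview

- Ring A's pyranone is the only ring built, and it is built first: carbonylative annulation of iodophenol 1 with alkyne 2 (through ynone 3) gives aldehyde 4. Ring B is bought intact as 7-hydroxychromone 5 and masked as pivalate 6.
- Key disconnection: the bond between C2 of ring B and the bridging carbon. C2 of 6, normally the electrophilic beta-carbon of the pyranone, is zincated (7) and used as a nucleophile on the aldehyde carbon of 4, giving carbinol 8.
- The bridging CH2 is the deoxygenated carbinol (9).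
- Last disconnection: the C5–CH2COCH3 bond of ring B, traced back to the peri C–H of 9 (ketone-directed C–H acylmethylation to 10), then pivalate removal to target 11.

Assumption: the target has no stereocentre (it is achiral), so no enantiocontrol is needed; the only stereocentre on the route (carbinol 8, racemic) is removed in step 4.

## Route

Step 1
Reactants: 1 3-hydroxy-2-iodo-4-methoxybenzaldehyde (2-iodoisovanillin); 2 3-methylbut-1-yne
Product: 4 2-isopropyl-8-methoxy-4-oxo-4H-chromene-5-carbaldehyde, via aryl ynone 3 (not isolated)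
Conditions: CO (20 bar), PdCl2(dppf) (3 mol%), 2 (2 equiv), Et2NH/THF, 100 °C, autoclave; 1 M HCl work-up
Reagents that add atoms: carbon monoxide, [C-]#[O+]
Why: Carbonylative Sonogashira coupling of the o-iodophenol gives ynone 3, which the secondary amine closes 6-endo (oxa-Michael) to the 2-isopropylchromone (carbonylative annulation); o-iodophenols are the proven substrates for this reaction and the aldehyde is a spectator.

Step 2
Reactants: 5 7-hydroxy-4H-chromen-4-one
Product: 6 4-oxo-4H-chromen-7-yl pivalate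
Conditions: PivCl (1.2 equiv), Et3N (1.5 equiv), DMAP (5 mol%), CH2Cl2, 0 °C to rt
Reagents that add atoms: pivaloyl chloride, CC(C)(C)C(=O)Cl
Why: DMAP-catalysed O-acylation of the only OH; the pivalate has no alpha-hydrogens, so it survives the amide-zinc base, TFA and the cationic rhodium step, and it leaves by mild methanolysis.

Step 3
Reactants: 6 4-oxo-4H-chromen-7-yl pivalate; 4 2-isopropyl-8-methoxy-4-oxo-4H-chromene-5-carbaldehyde
Product: 8 2-[hydroxy(2-isopropyl-8-methoxy-4-oxo-4H-chromen-5-yl)methyl]-4-oxo-4H-chromen-7-yl pivalate (racemic), via chromon-2-ylzinc chloride 7 (not isolated)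
Conditions: 6 (1.3 equiv), TMPZnCl·LiCl (1.25 equiv; TMP = 2,2,6,6-tetramethylpiperidide), THF, 25 °C, 1 h; then MgCl2 (1.3 equiv), 4 (1.0 equiv), THF, 0 °C to rt; aq. NH4Cl
Reagents that add atoms: none
Why: Deprotonative zincation with the hindered amide base removes the most acidic vinylic C2–H (alpha to the ring oxygen; C2-selective zincation of chromones with this base is known and ester-tolerant), turning the normally electrophilic C2 into a beta-acylvinyl (homoenolate-type, equally a masked acyl) anion that adds 1,2 to the aldehyde under MgCl2 acceleration (organozinc carbonyl addition); the new carbinol centre forms racemic and is erased in step 4.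

Step 4
Reactants: 8 2-[hydroxy(2-isopropyl-8-methoxy-4-oxo-4H-chromen-5-yl)methyl]-4-oxo-4H-chromen-7-yl pivalate
Product: 9 2-[(2-isopropyl-8-methoxy-4-oxo-4H-chromen-5-yl)methyl]-4-oxo-4H-chromen-7-yl pivalate
Conditions: Et3SiH (4 equiv), TFA/CH2Cl2 (1:2), 0 °C to rt
Reagents that add atoms: none
Why: Ionic hydrogenation (Kursanov–Parnes): TFA ionizes the benzylic alcohol, whose cation is stabilized by the para-methoxy group of ring A, and Et3SiH delivers hydride; both chromones and the pivalate are inert, and the only stereocentre disappears.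

Step 5
Reactants: 9 2-[(2-isopropyl-8-methoxy-4-oxo-4H-chromen-5-yl)methyl]-4-oxo-4H-chromen-7-yl pivalate
Product: 11 7-hydroxy-2-[(2-isopropyl-8-methoxy-4-oxo-4H-chromen-5-yl)methyl]-5-(2-oxopropyl)-4H-chromen-4-one (target), via pivalate-protected ketone 10 (not isolated)
Conditions: CH3C(O)CH=S(O)Me2 (1.5 equiv), [Cp*RhCl2]2 (4 mol%), AgSbF6 (16 mol%), NaOAc (30 mol%), HFIP, 70 °C; then evaporate, K2CO3 (1.5 equiv), MeOH, 0 °C to rt
Reagents that add atoms: dimethylsulfoxonium 2-oxopropylide, CC(=O)C=S(C)(C)=O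
Why: Proposed new method: the C4 carbonyl of ring B directs acetate-assisted peri C5–H metalation by [Cp*Rh(OAc)]+ (trivalent rhodium, five-membered rhodacycle, the mode known for ketone-directed C5 functionalization of chromones), the ylide then gives a rhodium carbene with loss of DMSO, and migratory insertion plus protodemetalation deliver Ar–CH2COCH3, the closest known type being C–H acylmethylation of arenes with sulfoxonium ylides under the same catalyst; ring A has no peri C–H, so only C5 of ring B reacts, and K2CO3/MeOH then transesterifies the activated aryl pivalate.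

## Compound list

1 | 3-hydroxy-2-iodo-4-methoxybenzaldehyde (2-iodoisovanillin) | COc1ccc(C=O)c(I)c1O | starting material
2 | 3-methylbut-1-yne | CC(C)C#C | starting material
3 | 1-(2-formyl-6-hydroxy-5-methoxyphenyl)-4-methylpent-2-yn-1-one | COc1ccc(C=O)c(C(=O)C#CC(C)C)c1O | intermediate
4 | 2-isopropyl-8-methoxy-4-oxo-4H-chromene-5-carbaldehyde | COc1ccc(C=O)c2c(=O)cc(C(C)C)oc12 | intermediate
5 | 7-hydroxy-4H-chromen-4-one | O=c1ccoc2cc(O)ccc12 | starting material
6 | 4-oxo-4H-chromen-7-yl pivalate | CC(C)(C)C(=O)Oc1ccc2c(c1)occc2=O | intermediate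
7 | [4-oxo-7-(pivaloyloxy)-4H-chromen-2-yl]zinc chloride (LiCl complex) | CC(C)(C)C(=O)Oc1ccc2c(c1)oc([Zn]Cl)cc2=O | intermediate
8 | 2-[hydroxy(2-isopropyl-8-methoxy-4-oxo-4H-chromen-5-yl)methyl]-4-oxo-4H-chromen-7-yl pivalate, racemic | COc1ccc(C(O)c2cc(=O)c3ccc(OC(=O)C(C)(C)C)cc3o2)c2c(=O)cc(C(C)C)oc12 | intermediate
9 | 2-[(2-isopropyl-8-methoxy-4-oxo-4H-chromen-5-yl)methyl]-4-oxo-4H-chromen-7-yl pivalate | COc1ccc(Cc2cc(=O)c3ccc(OC(=O)C(C)(C)C)cc3o2)c2c(=O)cc(C(C)C)oc12 | intermediate
10 | 2-[(2-isopropyl-8-methoxy-4-oxo-4H-chromen-5-yl)methyl]-4-oxo-5-(2-oxopropyl)-4H-chromen-7-yl pivalate | COc1ccc(Cc2cc(=O)c3c(CC(C)=O)cc(OC(=O)C(C)(C)C)cc3o2)c2c(=O)cc(C(C)C)oc12 | intermediate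
11 | 7-hydroxy-2-[(2-isopropyl-8-methoxy-4-oxo-4H-chromen-5-yl)methyl]-5-(2-oxopropyl)-4H-chromen-4-one (CNP0592286.0, achiral) | COc1ccc(Cc2cc(=O)c3c(CC(C)=O)cc(O)cc3o2)c2c(=O)cc(C(C)C)oc12 | target

## Step count and risks

Total steps: 5 (step 5 is one pot with two stages).
Longest linear sequence: 4 (5 → 6 → 8 → 9 → 11, or 1 → 4 → 8 → 9 → 11).

Steps most likely to fail, most risky first:

Step 5 (peri C–H acylmethylation, the least precedented step). Risks are poor turnover with the weakly coordinating ketone and carbene chemistry at the acidic bridging CH2. The fallback installs a C5 handle before the union; it sets out from aldehyde 4 and comes back at 10. 5,7-Dihydroxy-4H-chromen-4-one F4 (bought) is pivaloylated at the non-chelated 7-OH (PivCl, Et3N, CH2Cl2, 0 °C) to 5-hydroxy-4-oxo-4H-chromen-7-yl pivalate F5. F5 is triflated (Tf2O, pyridine) to 4-oxo-5-(trifluoromethylsulfonyloxy)-4H-chromen-7-yl pivalate F6. F6 is zincated at C2 as in step 3 to [4-oxo-7-(pivaloyloxy)-5-(trifluoromethylsulfonyloxy)-4H-chromen-2-yl]zinc chloride F7 and added to 4 to give 2-[hydroxy(2-isopropyl-8-methoxy-4-oxo-4H-chromen-5-yl)methyl]-4-oxo-5-(trifluoromethylsulfonyloxy)-4H-chromen-7-yl pivalate F8. F8 is deoxygenated as in step 4 to 2-[(2-isopropyl-8-methoxy-4-oxo-4H-chromen-5-yl)methyl]-4-oxo-5-(trifluoromethylsulfonyloxy)-4H-chromen-7-yl pivalate F9. The triflate of F9 is then coupled with acetonyltributylstannane (from Bu3SnOMe and isopropenyl acetate; PdCl2[P(o-tolyl)3]2, LiCl, toluene, 100 °C) to give 10, which is methanolysed as in step 5.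

Step 3 (key union). The C2 zincation has precedent; the weak point is the 1,2-addition of the electron-poor alkenylzinc to the aldehyde. The fallback changes the electrophile and the bond-forming event to a cross-coupling; it sets out from aldehyde 4, comes back at 9, and bypasses 8 and step 4. Aldehyde 4 is reduced (NaBH4, MeOH/THF, −20 °C) to 5-(hydroxymethyl)-2-isopropyl-8-methoxy-4H-chromen-4-one F1. F1 is converted (PBr3, CH2Cl2, 0 °C) to 5-(bromomethyl)-2-isopropyl-8-methoxy-4H-chromen-4-one F2. F2 is coupled with zinc reagent 7 under Pd(PPh3)4 (5 mol%, THF, 50 °C; Negishi-type benzylation) to give 9 directly.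

Step 4 (ionic deoxygenation). Ionization may be slow next to the electron-poor chromone, or the peri carbonyl of ring A may trap the cation. The fallback replaces cation/hydride chemistry by electron-transfer cleavage; it sets out from 8 and comes back at 9. Carbinol 8 is acetylated (Ac2O, pyridine, DMAP) to 2-[acetoxy(2-isopropyl-8-methoxy-4-oxo-4H-chromen-5-yl)methyl]-4-oxo-4H-chromen-7-yl pivalate F3. F3 is a gamma-acetoxy enone (vinylogous alpha-acyloxy ketone); SmI2 (2.5 equiv, THF/MeOH, −78 °C) expels acetate and protonation of the dienolate gives 9.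

## Further compounds

F1 | step 3 | 5-(hydroxymethyl)-2-isopropyl-8-methoxy-4H-chromen-4-one | COc1ccc(CO)c2c(=O)cc(C(C)C)oc12
F2 | step 3 | 5-(bromomethyl)-2-isopropyl-8-methoxy-4H-chromen-4-one | COc1ccc(CBr)c2c(=O)cc(C(C)C)oc12
F3 | step 4 | 2-[acetoxy(2-isopropyl-8-methoxy-4-oxo-4H-chromen-5-yl)methyl]-4-oxo-4H-chromen-7-yl pivalate, racemic | COc1ccc(C(OC(C)=O)c2cc(=O)c3ccc(OC(=O)C(C)(C)C)cc3o2)c2c(=O)cc(C(C)C)oc12
F4 | step 5 | 5,7-dihydroxy-4H-chromen-4-one | O=c1ccoc2cc(O)cc(O)c12
F5 | step 5 | 5-hydroxy-4-oxo-4H-chromen-7-yl pivalate | CC(C)(C)C(=O)Oc1cc(O)c2c(c1)occc2=O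
F6 | step 5 | 4-oxo-5-(trifluoromethylsulfonyloxy)-4H-chromen-7-yl pivalate | CC(C)(C)C(=O)Oc1cc(OS(=O)(=O)C(F)(F)F)c2c(c1)occc2=O
F7 | step 5 | [4-oxo-7-(pivaloyloxy)-5-(trifluoromethylsulfonyloxy)-4H-chromen-2-yl]zinc chloride | CC(C)(C)C(=O)Oc1cc(OS(=O)(=O)C(F)(F)F)c2c(c1)oc([Zn]Cl)cc2=O
F8 | step 5 | 2-[hydroxy(2-isopropyl-8-methoxy-4-oxo-4H-chromen-5-yl)methyl]-4-oxo-5-(trifluoromethylsulfonyloxy)-4H-chromen-7-yl pivalate, racemic | COc1ccc(C(O)c2cc(=O)c3c(OS(=O)(=O)C(F)(F)F)cc(OC(=O)C(C)(C)C)cc3o2)c2c(=O)cc(C(C)C)oc12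
F9 | step 5 | 2-[(2-isopropyl-8-methoxy-4-oxo-4H-chromen-5-yl)methyl]-4-oxo-5-(trifluoromethylsulfonyloxy)-4H-chromen-7-yl pivalate | COc1ccc(Cc2cc(=O)c3c(OS(=O)(=O)C(F)(F)F)cc(OC(=O)C(C)(C)C)cc3o2)c2c(=O)cc(C(C)C)oc12
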